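Remark on conventions: ring carbons carry eremophilane numbers throughout (decalin C1-C10; ring A = C1-C5, C10; ring B = C5-C10; C14 is the methyl on C5, C15 the methyl on C4, C11-C13 the isopropenyl group on C7). α is the face of H-10, β the face of the C5 methyl group. Cyclopentadienyl rings of zirconocene and titanocene species are drawn σ-bonded in SMILES.

## The problem

The target is a trans-fused eremophilane decalin with six stereocentres, five of them contiguous along C3-C4-C5-C10-C9, and C5 is quaternary with its methyl group cis to the C4 methyl and anti to H-10. The hard bond is the ring-fusion bond C5-C10, which joins the quaternary carbon to a tertiary one whose neighbour C9 must carry an equatorial oxygen. C3 and C4 can be made together in an open chain and then steer later events, because both substituents prefer to be equatorial on ring A; C5, C10 and C9 are best set in one operation under that bias. C7 lies α to the ketone, is epimerisable and should settle equatorial, away from the axial C5 methyl group, while C8, a carbonyl carbon in the target, is free to serve as a temporary stereocentre. The sensitive functions are the β,γ-unsaturated ketone (the isopropenyl double bond moves into conjugation under acid or base), the C9 α-acyloxy ketone (acyl migration, epimerisation), and two different enoate esters that tolerate neither hydrides, organometallics nor enolates. The acyl groups therefore have to come last, on hydroxyls that are unmasked one at a time. The enabling feature is that C5 and C10 are linked both through C4-C3-C2-C1 and through C6-C7-C8-C9, so that cutting C5-C10 leaves one ten-membered ring (C1-C10) in which a C5 cation faces an (E)-C9=C10 alkene across the ring and an oxygen on C8 can deliver the C9 oxygen from next door.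

## Retrosynthesis

**Acyl groups (C3-O and C9-O acyl bonds).** Target 34 is cut at the C3 ester to alcohol 32 and tigloyl chloride 33. Ester 31, the silyl-protected form of 32, is cut at C9 to α-ketol 29 and senecioyl chloride 30. These cuts come first because the enoates cannot be carried through the route, and acylation under pyridine/DMAP is mild enough for the finished isopropenyl ketone. The cost is sequential unmasking, arranged through a triethylsilyl ether on C9 and a triisopropylsilyl ether on C3 in 28.

**Isopropenyl group (C7-C11).** 28 comes from tertiary alcohol 27, and 27 from ketone 24 and acetone 25 by an aldol reaction. The group cannot be present earlier, since a second 1,1-disubstituted alkene would be protonated in the acid step. A late aldol uses the ketone that is needed anyway and lets the axial C5 methyl steer C7. The forward reaction must enolise towards C7 rather than the oxygenated C9, and the dehydration must take a methyl hydrogen.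

**Oxygen pattern of ring B (no skeletal bond).** 24 is traced through alcohol 23 to cis-diol 22, whose axial C8 and equatorial C9 hydroxyls differ enough to be told apart, and 22 to cyclic carbonate 21. This turns the differentiated ketone/ester pair into one symmetric protecting group.

**Key cut (C5-C10 and C9-O).** 21 is opened, via iminium salt 20, to cyclodecenyl carbamate 19. Cutting the central bond removes both rings, the quaternary centre and three stereocentres at once. Cuts at C4-C5 or C5-C6 would keep one ring but leave the quaternary centre to be made by alkylation next to existing stereocentres. The precursor has only C3, C4 and C8 as stereocentres. The forward reaction must bond at C10 and not C9, give the trans fusion, and deliver oxygen to C9 from the α-face. This requires the (8R) configuration, so C8 is treated as a controlling element and not as a by-product of ring closure.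

**Ten-membered ring (C8-C9).** 19 comes from (8R)-alcohol 17 and dimethylcarbamoyl chloride 18. 17 is reached from enone 16, 16 from the epimeric alcohols 15, and 15 from iodo aldehyde 14 by a CrCl2/NiCl2 closure. This cut is preferred to olefin metathesis at C9=C10 because the (E) geometry is fixed beforehand in the iodoalkene. The one stereocentre the closure cannot control is reset by oxidation and reagent-controlled reduction.

**Chain assembly (C5-C6 and C5=C14).** 14 is unmasked from acetal 13, 13 is the methylenation product of ketone 12, and 12 comes from Weinreb amide 9 and the Grignard reagent 11 of bromo acetal 10. The three-carbon piece arrives at the aldehyde oxidation level, so no separate protection and oxidation are needed. The iodoalkene is already in place, so no alkyne has to survive the titanium and magnesium reagents.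

**Stereotriad origin (C3-C4).** 9 is the silyl ether of 8, 8 the aminolysis product of aldol adduct 7, and 7 the syn aldol of acyl oxazolidinone 5, through its boron enolate 6, with aldehyde 4. The (S)-benzyl auxiliary gives the (2S,3R) adduct, which maps onto C4 and C3 of the target. Aldehyde 4 comes from alcohol 3 and that from pent-4-yn-1-ol 1 by hydrozirconation-iodination through 2.

## Roads not taken

Alternative 1: The cut takes C4-C5 and C1-C10 away from a preformed ring B. The forward key step starts from the enone A1, which is 3-methylcyclohex-2-en-1-one. Cu(OTf)2 with a chiral N-heterocyclic carbene ligand would deliver a vinyl group from a vinylaluminium reagent to C5 of A1, and the enolate so formed would be allylated at C10 to give the ketone A2, which is (2R,3R)-2-allyl-3-methyl-3-vinylcyclohexan-1-one.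
- Merits: the quaternary C5 is set by a catalyst, two C-C bonds form in one flask from the commodity enone A1, and anti alkylation gives the correct C5/C10 relationship. In brevity and in avoiding an auxiliary this opening is better than the twelve-step front end chosen here.
- Weak points: no ring closes. Ring A must still be closed across C3-C4 (metathesis of the two alkenes of A2 would give a five-membered ring), with C3 and C4 set afterwards relative to C5. The ring B carbonyl of A2 sits at C9, so a transposition to C8, a stereoselective C9 oxygenation and the C7 side chain all remain. Aluminium enolates are also sluggish towards allyl halides.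
- Comparison: the chosen plan sets C5, C10 and C9, closes both rings and places both ring B oxygens in one step, so the distance from 21 to the target is shorter and better defined than from A2.

Alternative 2: The cut is C7-C8. A monocyclic ring A aldehyde A3 (C8 = CHO, a prenyl group on C5, both esters in place) would undergo a carbonyl-ene reaction under Me2AlCl to give the 8β-alcohol A4, and one oxidation would finish the synthesis.
- Merits: the isopropenyl group arises directly from the prenyl group with no regiochemical choice, ring B closes through a chair transition state that places C7 equatorial, and the endgame is one step. In this respect the road is clearly better than the aldol-dehydration and double deprotection used here.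
- Weak points: A3 must carry five stereocentres on one ring, including the quaternary C5 between C4 and C10, and an epimerisable α-acyloxy aldehyde at C9, all made without the bias of a decalin. The Lewis acid must choose the aldehyde over two enoate carbonyls, and both enoates must survive the whole construction of A3.
- Comparison: the difficulty is moved into the precursor A3 rather than removed. The chosen plan pays nine steps after its key step but solves C5/C10/C9 with an (E)-alkene and a chair conformer.

Alternative 3: The cut is C5-C10 together with C6-C7. An acyclic trienal A5, with an (E)-β-methyl enal and a 2-silyloxy diene joined by C1-C4, would undergo an intramolecular Diels–Alder reaction to the 6β-formyl silyl enol ether A6.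
- Merits: two C-C bonds and both rings form at once from an open chain, no medium ring has to be closed (an advantage over the CrCl2/NiCl2 closure here), and the enol ether of A6 is a handle for the C8 ketone and for oxidation at C9.
- Weak points: the dienophile of A5 is a trisubstituted, β,β-disubstituted enal that must create the quaternary centre, so reactivity is low. Trans selectivity in decalin-forming cycloadditions of this tether length is not dependable. The formyl carbon on C6 of A6 is absent from the target and has to be excised. The C9 oxygen must still be introduced with stereocontrol.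
- Comparison: A6 is reached more convergently than 21. Against this, the chosen plan installs the C9 oxygen in the ring-forming step, carries no surplus carbon, and derives its trans fusion from anti addition to an (E)-alkene.

Key step: step 13

## Route

Step 1
Reactants: 1 pent-4-yn-1-ol
Product: 3 (E)-5-iodopent-4-en-1-ol, via bis-zirconated alkenyl alkoxide 2 (not isolated)
Conditions: Cp2Zr(H)Cl (2.2 equiv), THF, rt; I2, 0 °C; aq. work-up
Reagents that add atoms: iodine, II
Why: Hydrozirconation of the terminal alkyne is a syn addition that places zirconium on the terminal carbon, and iodinolysis of the C-Zr bond with retention gives the (E)-iodoalkene. The first equivalent of Cp2Zr(H)Cl is consumed by the hydroxyl as a zirconium alkoxide that is hydrolysed on work-up.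

Step 2
Reactants: 3 (E)-5-iodopent-4-en-1-ol
Product: 4 (E)-5-iodopent-4-enal
Conditions: Dess–Martin periodinane, NaHCO3, CH2Cl2, 0 °C → rt
Reagents that add atoms: none
Why: Dess–Martin oxidation of a primary alcohol stops at the aldehyde under buffered, non-aqueous conditions and leaves the iodoalkene untouched.

Step 3
Reactants: 5 (4S)-4-benzyl-3-propanoyl-1,3-oxazolidin-2-one; 4 (E)-5-iodopent-4-enal
Product: 7 (4S)-4-benzyl-3-[(2S,3R,6E)-3-hydroxy-7-iodo-2-methylhept-6-enoyl]-1,3-oxazolidin-2-one, via dibutylboron (Z)-enolate 6 (not isolated)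
Conditions: Bu2BOTf, iPr2NEt, CH2Cl2, −78 → 0 °C; 4, −78 → 0 °C; H2O2, MeOH, pH 7 buffer, 0 °C
Reagents that add atoms: none
Why: Evans syn aldol reaction: the (Z)-boron enolate reacts through a closed chair transition state on the face away from the benzyl group, which should give the (2S,3R) adduct. These two centres become C4 and C3 of the target.

Step 4
Reactants: 7 (4S)-4-benzyl-3-[(2S,3R,6E)-3-hydroxy-7-iodo-2-methylhept-6-enoyl]-1,3-oxazolidin-2-one
Product: 8 (2S,3R,6E)-3-hydroxy-7-iodo-N-methoxy-N,2-dimethylhept-6-enamide
Conditions: MeNH(OMe)·HCl, AlMe3, CH2Cl2, −15 → 0 °C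
Reagents that add atoms: N,O-dimethylhydroxylamine hydrochloride, CNOC.Cl
Why: Weinreb aminolysis with the aluminium amide. The free β-hydroxyl directs aluminium to the exocyclic carbonyl, so the auxiliary is released intact and the α-centre is not epimerised.

Step 5
Reactants: 8 (2S,3R,6E)-3-hydroxy-7-iodo-N-methoxy-N,2-dimethylhept-6-enamide
Product: 9 (2S,3R,6E)-7-iodo-N-methoxy-N,2-dimethyl-3-[(triisopropylsilyl)oxy]hept-6-enamide
Conditions: iPr3SiOTf, 2,6-lutidine, CH2Cl2, 0 °C → rt
Reagents that add atoms: triisopropylsilyl trifluoromethanesulfonate, CC(C)[Si](OS(=O)(=O)C(F)(F)F)(C(C)C)C(C)C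
Why: Silylation of a secondary alcohol with a silyl triflate and a hindered base. The triisopropylsilyl ether is chosen because it should survive the organometallic steps, dilute aqueous acid and CF3CO2H.

Step 6
Reactants: 10 2-(2-bromoethyl)-1,3-dioxolane; 9 (2S,3R,6E)-7-iodo-N-methoxy-N,2-dimethyl-3-[(triisopropylsilyl)oxy]hept-6-enamide
Product: 12 (4S,5R,8E)-1-(1,3-dioxolan-2-yl)-9-iodo-4-methyl-5-[(triisopropylsilyl)oxy]non-8-en-3-one, via [2-(1,3-dioxolan-2-yl)ethyl]magnesium bromide 11 (not isolated)
Conditions: 10, Mg, THF, 25 °C; then 9, THF, 0 °C; aq. NH4Cl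
Reagents that add atoms: none
Why: Weinreb ketone synthesis: the Grignard reagent adds once and the magnesium chelate holds until work-up, so there is no over-addition and the α-stereocentre is not enolised. Iodine-magnesium exchange at an alkenyl iodide is slow at 0 °C.

Step 7
Reactants: 12 (4S,5R,8E)-1-(1,3-dioxolan-2-yl)-9-iodo-4-methyl-5-[(triisopropylsilyl)oxy]non-8-en-3-one
Product: 13 2-[(4R,5R,8E)-9-iodo-4-methyl-3-methylidene-5-[(triisopropylsilyl)oxy]non-8-en-1-yl]-1,3-dioxolane
Conditions: Cp2TiMe2, toluene/THF, 65 °C, dark
Reagents that add atoms: dimethyltitanocene Cp2TiMe2, C[Ti](C)(C1C=CC=C1)C1C=CC=C1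
Why: Petasis methylenation: the thermally generated Cp2Ti=CH2 is non-basic, so the hindered, enolisable ketone should be methylenated without epimerising the adjacent centre or eliminating the β-silyloxy group. The acetal and the iodoalkene are tolerated (the descriptor of the methyl-bearing carbon changes to R by priority only).

Step 8
Reactants: 13 2-[(4R,5R,8E)-9-iodo-4-methyl-3-methylidene-5-[(triisopropylsilyl)oxy]non-8-en-1-yl]-1,3-dioxolane
Product: 14 (5R,6R,9E)-10-iodo-5-methyl-4-methylidene-6-[(triisopropylsilyl)oxy]dec-9-enal
Conditions: 1 M aq. HCl, THF, rt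
Reagents that add atoms: water, O
Why: Acid-catalysed acetal hydrolysis. The triisopropylsilyl ether, the iodoalkene and the 1,1-disubstituted alkene are inert to dilute aqueous acid at room temperature.

Step 9
Reactants: 14 (5R,6R,9E)-10-iodo-5-methyl-4-methylidene-6-[(triisopropylsilyl)oxy]dec-9-enal
Product: 15 (2E,6R,7R)-7-methyl-8-methylidene-6-[(triisopropylsilyl)oxy]cyclodec-2-en-1-ol as a mixture of both C1 epimers (C1 = C8 of the target)
Conditions: CrCl2 (8 equiv), NiCl2 (2 mol %), DMSO/THF, rt, slow addition, final 0.003 M
Reagents that add atoms: none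
Why: Nozaki–Hiyama–Kishi reaction: zerovalent nickel formed from NiCl2 inserts into the C-I bond, the alkenyl group passes to trivalent chromium and adds only to the aldehyde with retention of the (E) geometry, closing C8-C9. High dilution favours ring closure; the carbinol configuration is not controlled here and is reset in steps 10 and 11.

Step 10
Reactants: 15 (2E,6R,7R)-7-methyl-8-methylidene-6-[(triisopropylsilyl)oxy]cyclodec-2-en-1-ol (both C1 epimers)
Product: 16 (2E,6R,7R)-7-methyl-8-methylidene-6-[(triisopropylsilyl)oxy]cyclodec-2-en-1-one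
Conditions: Dess–Martin periodinane, NaHCO3, CH2Cl2, 0 °C
Reagents that add atoms: none
Why: Dess–Martin oxidation converges both epimers on one enone under neutral conditions that should not isomerise the strained (E)-alkene.

Step 11
Reactants: 16 (2E,6R,7R)-7-methyl-8-methylidene-6-[(triisopropylsilyl)oxy]cyclodec-2-en-1-one
Product: 17 (1R,2E,6R,7R)-7-methyl-8-methylidene-6-[(triisopropylsilyl)oxy]cyclodec-2-en-1-ol
Conditions: (S)-2-methyl-CBS-oxazaborolidine, catecholborane, toluene, −78 °C
Reagents that add atoms: none
Why: Corey–Bakshi–Shibata reduction: with the alkenyl arm acting as the larger substituent, the (S)-catalyst should deliver hydride to the face that gives the (1R) allylic alcohol (8R in target numbering). Catecholborane at −78 °C reduces 1,2 and should not hydroborate the methylidene group.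

Step 12
Reactants: 17 (1R,2E,6R,7R)-7-methyl-8-methylidene-6-[(triisopropylsilyl)oxy]cyclodec-2-en-1-ol; 18 dimethylcarbamoyl chloride
Product: 19 (1R,2E,6R,7R)-7-methyl-8-methylidene-6-[(triisopropylsilyl)oxy]cyclodec-2-en-1-yl dimethylcarbamate
Conditions: NaH, THF, 0 °C; 18, 0 °C → rt
Reagents that add atoms: none
Why: O-Carbamoylation of the sodium alkoxide by acyl substitution; the carbinol centre is not touched.

Step 13
Reactants: 19 (1R,2E,6R,7R)-7-methyl-8-methylidene-6-[(triisopropylsilyl)oxy]cyclodec-2-en-1-yl dimethylcarbamate
Product: 21 (3R,4R,5R,8R,9S,10R)-3α-(triisopropylsilyloxy)-11,12,13-trinoreremophilane-8α,9α-diyl carbonate, via iminium carbonate trifluoroacetate 20 (not isolated)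
Conditions: CF3CO2H (5 equiv), CH2Cl2, −40 → −10 °C; then aq. NaHCO3, rt
Reagents that add atoms: water, O
Why: CF3CO2H protonates the more basic 1,1-disubstituted C5=C14 alkene in the Markovnikov sense, which creates the tertiary C5 cation and turns C14 into the angular methyl group. In a chair-chair conformer of the ten-membered ring the (E)-C9=C10 alkene bonds to the cation through C10 while the carbamate carbonyl oxygen bonds to C9 on the opposite alkene face, giving the 2-(dimethyliminio)-1,3-dioxolane salt 20, which aqueous bicarbonate hydrolyses to carbonate 21 with loss of dimethylamine. The closest known reaction type is the acid-induced transannular cyclisation of (E)-cyclodeca-1,5-dienes to trans-decalins (germacrane-to-eudesmane type), joined here to the carbonyl-oxygen participation of allylic carbamates familiar from halocyclisations that give cyclic carbonates. Relative to the C9=C10 bond, ring B closes in the 6-endo-trig mode and ring A in the 6-exo-trig mode, and the temporary dioxolane ring closes 5-exo. C5 is set by the chair of the forming ring A: the alkene approaches the cation face that keeps the C4 methyl and the C3 silyloxy group equatorial, because the other chair would place the silyloxy group syn-diaxial to the new angular methyl group; this fixes the C4 and C5 methyl groups cis. C10 follows from the chair-chair geometry, which gives the trans ring fusion (H-10 anti to the C5 methyl group), and C9 from anti addition across the (E)-alkene, which places its oxygen equatorial (9α). The (8R) carbamate sits axial on the α-face of the forming ring B and can reach C9 only from that face, so the demands of C3/C4 and of C8 are matched and the carbonate is cis-fused. The step needs bonding at C10 and not C9, secured by the six-membered ring preference and by carbamate stabilisation of charge at C9, and it needs ring closure to outrun proton loss from C5, which low temperature and the proximity of the alkene across the ring should ensure.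

Step 14
Reactants: 21 (3R,4R,5R,8R,9S,10R)-3α-(triisopropylsilyloxy)-11,12,13-trinoreremophilane-8α,9α-diyl carbonate
Product: 22 (3R,4R,5R,8R,9S,10R)-3α-(triisopropylsilyloxy)-11,12,13-trinoreremophilane-8α,9α-diol
Conditions: K2CO3, MeOH, rt
Reagents that add atoms: none
Why: Base-catalysed methanolysis (transesterification) of the strained five-membered cyclic carbonate; the silyl ether is inert.

Step 15
Reactants: 22 (3R,4R,5R,8R,9S,10R)-3α-(triisopropylsilyloxy)-11,12,13-trinoreremophilane-8α,9α-diol
Product: 23 (3R,4R,5R,8R,9S,10R)-9α-(triethylsilyloxy)-3α-(triisopropylsilyloxy)-11,12,13-trinoreremophilan-8α-ol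
Conditions: Et3SiCl, imidazole, CH2Cl2, −20 °C
Reagents that add atoms: chlorotriethylsilane, CC[Si](Cl)(CC)CC
Why: Sterically governed monosilylation of a cis-1,2-diol on a rigid chair: the equatorial C9 hydroxyl should react faster than the axial C8 hydroxyl, which is flanked by two 1,3-diaxial hydrogens.

Step 16
Reactants: 23 (3R,4R,5R,8R,9S,10R)-9α-(triethylsilyloxy)-3α-(triisopropylsilyloxy)-11,12,13-trinoreremophilan-8α-ol
Product: 24 (3R,4R,5R,9S,10R)-9α-(triethylsilyloxy)-3α-(triisopropylsilyloxy)-11,12,13-trinoreremophilan-8-one
Conditions: Dess–Martin periodinane, pyridine, CH2Cl2, rt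
Reagents that add atoms: none
Why: Dess–Martin oxidation of the remaining axial secondary alcohol. The buffered medium should prevent silyl migration, and the equatorial C9 substituent is already in its stable configuration.

Step 17
Reactants: 24 (3R,4R,5R,9S,10R)-9α-(triethylsilyloxy)-3α-(triisopropylsilyloxy)-11,12,13-trinoreremophilan-8-one; 25 acetone
Product: 27 (3R,4R,5R,7S,9S,10R)-11-hydroxy-9α-(triethylsilyloxy)-3α-(triisopropylsilyloxy)eremophilan-8-one, via lithium C7-enolate 26 (not isolated)
Conditions: LiN(iPr)2, THF, −78 °C; 25, −78 °C; AcOH, −78 °C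
Reagents that add atoms: none
Why: Kinetic deprotonation occurs at the C7 methylene and not at the hindered, oxygen-bearing C9, and the enolate undergoes aldol addition to acetone. The axial C5 methyl group blocks the β-face of C7 (1,3-diaxial), so the new group should end up equatorial (7α), which is also the thermodynamic position.

Step 18
Reactants: 27 (3R,4R,5R,7S,9S,10R)-11-hydroxy-9α-(triethylsilyloxy)-3α-(triisopropylsilyloxy)eremophilan-8-one
Product: 28 (3R,4R,5R,7S,9S,10R)-9α-(triethylsilyloxy)-3α-(triisopropylsilyloxy)eremophil-11-en-8-one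
Conditions: SOCl2, pyridine, CH2Cl2, −20 → 0 °C
Reagents that add atoms: none
Why: Dehydration of the tertiary alcohol through its chlorosulfite with pyridine-mediated E2 removal of a methyl hydrogen, which is statistically and sterically favoured over the hindered C7-H. This should give the non-conjugated isopropenyl group without disturbing C7.

Step 19
Reactants: 28 (3R,4R,5R,7S,9S,10R)-9α-(triethylsilyloxy)-3α-(triisopropylsilyloxy)eremophil-11-en-8-one
Product: 29 (3R,4R,5R,7S,9S,10R)-9α-hydroxy-3α-(triisopropylsilyloxy)eremophil-11-en-8-one
Conditions: HF·pyridine, pyridine, THF, 0 °C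
Reagents that add atoms: none
Why: Fluoride-mediated desilylation removes the triethylsilyl ether much faster than the hindered triisopropylsilyl ether. The pyridine-buffered medium should not move the isopropenyl double bond into conjugation.

Step 20
Reactants: 29 (3R,4R,5R,7S,9S,10R)-9α-hydroxy-3α-(triisopropylsilyloxy)eremophil-11-en-8-one; 30 3-methylbut-2-enoyl chloride
Product: 31 (3R,4R,5R,7S,9S,10R)-8-oxo-3α-(triisopropylsilyloxy)eremophil-11-en-9α-yl 3-methylbut-2-enoate
Conditions: pyridine, DMAP (cat.), CH2Cl2, 0 °C → rt
Reagents that add atoms: none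
Why: DMAP-catalysed acylation of the secondary α-ketol. Pyridine instead of a trialkylamine limits vinylketene formation and thus deconjugation of the senecioyl group.

Step 21
Reactants: 31 (3R,4R,5R,7S,9S,10R)-8-oxo-3α-(triisopropylsilyloxy)eremophil-11-en-9α-yl 3-methylbut-2-enoate
Product: 32 (3R,4R,5R,7S,9S,10R)-3α-hydroxy-8-oxoeremophil-11-en-9α-yl 3-methylbut-2-enoate
Conditions: HF·pyridine, THF, rt
Reagents that add atoms: none
Why: Si-O cleavage by HF·pyridine; the ester, the ketone and the isopropenyl group should be stable to this weakly acidic fluoride source.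

Step 22
Reactants: 32 (3R,4R,5R,7S,9S,10R)-3α-hydroxy-8-oxoeremophil-11-en-9α-yl 3-methylbut-2-enoate; 33 (E)-2-methylbut-2-enoyl chloride
Product: 34 (3R,4R,5R,7S,9S,10R)-9α-(3-methylbut-2-enoyloxy)-8-oxoeremophil-11-en-3α-yl (E)-2-methylbut-2-enoate (CNP0375730.3)
Conditions: pyridine, DMAP, CH2Cl2, rt
Reagents that add atoms: none
Why: DMAP-catalysed acylation of the equatorial C3 alcohol; the (E)-tigloyl geometry is the stable one and is retained.

## Compound list

1 | pent-4-yn-1-ol | C#CCCCO | starting material
2 | bis-zirconated alkenyl alkoxide (E)-Cp2Zr(Cl)CH=CH(CH2)3OZr(Cl)Cp2 | Cl[Zr](/C=C/CCCO[Zr](Cl)(C1C=CC=C1)C1C=CC=C1)(C1C=CC=C1)C1C=CC=C1 | intermediate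
3 | (E)-5-iodopent-4-en-1-ol | OCCC/C=C/I | intermediate
4 | (E)-5-iodopent-4-enal | O=CCC/C=C/I | intermediate
5 | (4S)-4-benzyl-3-propanoyl-1,3-oxazolidin-2-one | CCC(=O)N1[C@@H](Cc2ccccc2)COC1=O | starting material
6 | dibutylboron (Z)-enolate of 5 | C/C=C(\OB(CCCC)CCCC)N1[C@@H](Cc2ccccc2)COC1=O | intermediate
7 | (4S)-4-benzyl-3-[(2S,3R,6E)-3-hydroxy-7-iodo-2-methylhept-6-enoyl]-1,3-oxazolidin-2-one | O=C(N1[C@@H](Cc2ccccc2)COC1=O)[C@@H](C)[C@H](O)CC/C=C/I | intermediate
8 | (2S,3R,6E)-3-hydroxy-7-iodo-N-methoxy-N,2-dimethylhept-6-enamide | CON(C)C(=O)[C@@H](C)[C@H](O)CC/C=C/I | intermediate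
9 | (2S,3R,6E)-7-iodo-N-methoxy-N,2-dimethyl-3-[(triisopropylsilyl)oxy]hept-6-enamide | CON(C)C(=O)[C@@H](C)[C@H](O[Si](C(C)C)(C(C)C)C(C)C)CC/C=C/I | intermediate
10 | 2-(2-bromoethyl)-1,3-dioxolane | BrCCC1OCCO1 | starting material
11 | [2-(1,3-dioxolan-2-yl)ethyl]magnesium bromide | Br[Mg]CCC1OCCO1 | intermediate
12 | (4S,5R,8E)-1-(1,3-dioxolan-2-yl)-9-iodo-4-methyl-5-[(triisopropylsilyl)oxy]non-8-en-3-one | O1CCOC1CCC(=O)[C@@H](C)[C@H](O[Si](C(C)C)(C(C)C)C(C)C)CC/C=C/I | intermediate
13 | 2-[(4R,5R,8E)-9-iodo-4-methyl-3-methylidene-5-[(triisopropylsilyl)oxy]non-8-en-1-yl]-1,3-dioxolane | O1CCOC1CCC(=C)[C@@H](C)[C@H](O[Si](C(C)C)(C(C)C)C(C)C)CC/C=C/I | intermediate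
14 | (5R,6R,9E)-10-iodo-5-methyl-4-methylidene-6-[(triisopropylsilyl)oxy]dec-9-enal | O=CCCC(=C)[C@@H](C)[C@H](O[Si](C(C)C)(C(C)C)C(C)C)CC/C=C/I | intermediate
15 | (2E,6R,7R)-7-methyl-8-methylidene-6-[(triisopropylsilyl)oxy]cyclodec-2-en-1-ol, both C1 epimers | C1CC(=C)[C@@H](C)[C@H](O[Si](C(C)C)(C(C)C)C(C)C)CC/C=C/C1O | intermediate
16 | (2E,6R,7R)-7-methyl-8-methylidene-6-[(triisopropylsilyl)oxy]cyclodec-2-en-1-one | C1CC(=C)[C@@H](C)[C@H](O[Si](C(C)C)(C(C)C)C(C)C)CC/C=C/C1=O | intermediate
17 | (1R,2E,6R,7R)-7-methyl-8-methylidene-6-[(triisopropylsilyl)oxy]cyclodec-2-en-1-ol | C1CC(=C)[C@@H](C)[C@H](O[Si](C(C)C)(C(C)C)C(C)C)CC/C=C/[C@@H]1O | intermediate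
18 | dimethylcarbamoyl chloride | CN(C)C(Cl)=O | starting material
19 | (1R,2E,6R,7R)-7-methyl-8-methylidene-6-[(triisopropylsilyl)oxy]cyclodec-2-en-1-yl dimethylcarbamate | C1CC(=C)[C@@H](C)[C@H](O[Si](C(C)C)(C(C)C)C(C)C)CC/C=C/[C@@H]1OC(=O)N(C)C | intermediate
20 | 8α,9α-[(dimethyliminio)methylenedioxy]-3α-(triisopropylsilyloxy)-11,12,13-trinoreremophilane trifluoroacetate (iminium carbonate of 21) | C1C[C@]2(C)[C@@H](C)[C@H](O[Si](C(C)C)(C(C)C)C(C)C)CC[C@H]2[C@H](OC(=[N+](C)C)O3)[C@@H]13.[O-]C(=O)C(F)(F)F | intermediate
21 | (3R,4R,5R,8R,9S,10R)-3α-(triisopropylsilyloxy)-11,12,13-trinoreremophilane-8α,9α-diyl carbonate (4β,5β-dimethyl, 10α-H) | C1C[C@]2(C)[C@@H](C)[C@H](O[Si](C(C)C)(C(C)C)C(C)C)CC[C@H]2[C@H](OC(=O)O3)[C@@H]13 | intermediate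
22 | (3R,4R,5R,8R,9S,10R)-3α-(triisopropylsilyloxy)-11,12,13-trinoreremophilane-8α,9α-diol | C1C[C@]2(C)[C@@H](C)[C@H](O[Si](C(C)C)(C(C)C)C(C)C)CC[C@H]2[C@H](O)[C@@H]1O | intermediate
23 | (3R,4R,5R,8R,9S,10R)-9α-(triethylsilyloxy)-3α-(triisopropylsilyloxy)-11,12,13-trinoreremophilan-8α-ol | C1C[C@]2(C)[C@@H](C)[C@H](O[Si](C(C)C)(C(C)C)C(C)C)CC[C@H]2[C@H](O[Si](CC)(CC)CC)[C@@H]1O | intermediate
24 | (3R,4R,5R,9S,10R)-9α-(triethylsilyloxy)-3α-(triisopropylsilyloxy)-11,12,13-trinoreremophilan-8-one | C1C[C@]2(C)[C@@H](C)[C@H](O[Si](C(C)C)(C(C)C)C(C)C)CC[C@H]2[C@H](O[Si](CC)(CC)CC)C1=O | intermediate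
25 | acetone | CC(C)=O | starting material
26 | lithium C7-enolate of 24 | [Li]OC1=CC[C@]2(C)[C@@H](C)[C@H](O[Si](C(C)C)(C(C)C)C(C)C)CC[C@H]2[C@@H]1O[Si](CC)(CC)CC | intermediate
27 | (3R,4R,5R,7S,9S,10R)-11-hydroxy-9α-(triethylsilyloxy)-3α-(triisopropylsilyloxy)eremophilan-8-one (7α-(2-hydroxypropan-2-yl)) | CC(C)(O)[C@@H]1C[C@]2(C)[C@@H](C)[C@H](O[Si](C(C)C)(C(C)C)C(C)C)CC[C@H]2[C@H](O[Si](CC)(CC)CC)C1=O | intermediate
28 | (3R,4R,5R,7S,9S,10R)-9α-(triethylsilyloxy)-3α-(triisopropylsilyloxy)eremophil-11-en-8-one | C=C(C)[C@@H]1C[C@]2(C)[C@@H](C)[C@H](O[Si](C(C)C)(C(C)C)C(C)C)CC[C@H]2[C@H](O[Si](CC)(CC)CC)C1=O | intermediate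
29 | (3R,4R,5R,7S,9S,10R)-9α-hydroxy-3α-(triisopropylsilyloxy)eremophil-11-en-8-one | C=C(C)[C@@H]1C[C@]2(C)[C@@H](C)[C@H](O[Si](C(C)C)(C(C)C)C(C)C)CC[C@H]2[C@H](O)C1=O | intermediate
30 | 3-methylbut-2-enoyl chloride (senecioyl chloride) | CC(C)=CC(Cl)=O | starting material
31 | (3R,4R,5R,7S,9S,10R)-8-oxo-3α-(triisopropylsilyloxy)eremophil-11-en-9α-yl 3-methylbut-2-enoate | C=C(C)[C@@H]1C[C@]2(C)[C@@H](C)[C@H](O[Si](C(C)C)(C(C)C)C(C)C)CC[C@H]2[C@H](OC(=O)C=C(C)C)C1=O | intermediate
32 | (3R,4R,5R,7S,9S,10R)-3α-hydroxy-8-oxoeremophil-11-en-9α-yl 3-methylbut-2-enoate | C=C(C)[C@@H]1C[C@]2(C)[C@@H](C)[C@H](O)CC[C@H]2[C@H](OC(=O)C=C(C)C)C1=O | intermediate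
33 | (E)-2-methylbut-2-enoyl chloride (tigloyl chloride) | ClC(=O)/C(C)=C/C | starting material
34 | (3R,4R,5R,7S,9S,10R)-9α-(3-methylbut-2-enoyloxy)-8-oxoeremophil-11-en-3α-yl (E)-2-methylbut-2-enoate (CNP0375730.3) | C=C(C)[C@@H]1C[C@]2(C)[C@@H](C)[C@H](OC(=O)/C(C)=C/C)CC[C@H]2[C@H](OC(=O)C=C(C)C)C1=O | target

## Step count and least certain steps

Total: 22 steps. Longest linear sequence: 22 steps (1 → 34). Compounds 5, 10, 18, 25, 30 and 33 are bought and enter without separate steps.

**Step 13 (key step).** The likeliest failure is proton loss from the C5 cation into the ring, or its capture by trifluoroacetate, before the alkene engages. The alkene is deactivated by its allylic oxygen, and proton loss towards C4 would also erase that stereocentre. Slow ionisation of the allylic carbamate or partial loss of the silyl ether are secondary worries.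
Fallback, from 19 back to 21: initiate with divalent mercury instead of a proton. Hg(OCOCF3)2 in CH2Cl2/MeNO2 at −20 °C would add to the methylidene group with mercury on C14. The same transannular bond formation, carbamate capture and bicarbonate hydrolysis should follow, without a strongly acidic medium and without an escape by deprotonation, since reversal only regenerates 19. Exchange with NaCl would then give the 14-(chloromercurio) derivative of carbonate 21, F1. Reductive demercuration with NaBH4/NaOH converts CH2HgCl into the angular methyl group and returns the route to 21.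

**Step 9.** Bimolecular coupling and protodemetalation of the alkenylchromium species may outrun the slow, strained ten-membered closure.
Fallback, from 13 back to 17: change the closing nucleophile from an alkenylchromium species to an alkenylzinc species under amino-alcohol catalysis. Dehydroiodination of 13 with LiN(iPr)2 in THF would give the terminal alkyne 2-[(4R,5R)-4-methyl-3-methylidene-5-[(triisopropylsilyl)oxy]non-8-yn-1-yl]-1,3-dioxolane, F2. Acetal hydrolysis as in step 8 would give the ynal (5R,6R)-5-methyl-4-methylidene-6-[(triisopropylsilyl)oxy]dec-9-ynal, F3. Chemoselective hydroboration of the alkyne with dicyclohexylborane would give the alkenylborane (5R,6R,9E)-10-(dicyclohexylboranyl)-5-methyl-4-methylidene-6-[(triisopropylsilyl)oxy]dec-9-enal, F4. Boron-to-zinc exchange with Et2Zn would give the alkenylzinc compound ethyl[(1E,5R,6R)-6-methyl-7-methylidene-10-oxo-5-[(triisopropylsilyl)oxy]dec-1-en-1-yl]zinc, F5. Its intramolecular addition to the aldehyde at high dilution, catalysed by 3-exo-(dimethylamino)isoborneol, closes the same C8-C9 bond. The enantiomer of the amino alcohol is chosen that directs the alkenyl group to the aldehyde face leading to 8R. After aqueous work-up this gives 17 directly under ligand control and bypasses 14, 15 and 16.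

**Step 11.** Facial selectivity may be poor if peripheral attack dictated by the ring conformation competes with catalyst control.
Fallback, from 15 back to 17: omit the oxidation. The two epimers of 15 are separated, and the (1R) epimer is 17. The (1S) epimer is inverted by a Mitsunobu reaction (4-nitrobenzoic acid, PPh3, diisopropyl azodicarboxylate) to (1R,2E,6R,7R)-7-methyl-8-methylidene-6-[(triisopropylsilyl)oxy]cyclodec-2-en-1-yl 4-nitrobenzoate, F6. Methanolysis with K2CO3/MeOH gives 17.

**Step 15.** Discrimination between the two hydroxyls may be insufficient, leading to silylation at C8 or at both oxygens.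
Fallback, from 22 back to 24: oxidise first and protect second. Heating 22 with Bu2SnO in toluene would give the dibutylstannylene acetal of 22, F7. Treatment with Br2, a protocol that oxidises the carbinol bearing the axial oxygen of a cis-diol, would give (3R,4R,5R,9S,10R)-9α-hydroxy-3α-(triisopropylsilyloxy)-11,12,13-trinoreremophilan-8-one, F8. Silylation with Et3SiOTf/2,6-lutidine then gives 24 and bypasses 23.

**Step 18.** Elimination may take the acidic C7 hydrogen instead of a methyl hydrogen, giving the conjugated isopropylidene ketone, or the product may isomerise on contact with base.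

## Further compounds

F1 | step 13 | 14-(chloromercurio) derivative of 21: 14-(chloromercurio)-3α-(triisopropylsilyloxy)-11,12,13-trinoreremophilane-8α,9α-diyl carbonate | C1C[C@]2(C[Hg]Cl)[C@@H](C)[C@H](O[Si](C(C)C)(C(C)C)C(C)C)CC[C@H]2[C@H](OC(=O)O3)[C@@H]13
F2 | step 9 | 2-[(4R,5R)-4-methyl-3-methylidene-5-[(triisopropylsilyl)oxy]non-8-yn-1-yl]-1,3-dioxolane | O1CCOC1CCC(=C)[C@@H](C)[C@H](O[Si](C(C)C)(C(C)C)C(C)C)CCC#C
F3 | step 9 | (5R,6R)-5-methyl-4-methylidene-6-[(triisopropylsilyl)oxy]dec-9-ynal | O=CCCC(=C)[C@@H](C)[C@H](O[Si](C(C)C)(C(C)C)C(C)C)CCC#C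
F4 | step 9 | (5R,6R,9E)-10-(dicyclohexylboranyl)-5-methyl-4-methylidene-6-[(triisopropylsilyl)oxy]dec-9-enal | O=CCCC(=C)[C@@H](C)[C@H](O[Si](C(C)C)(C(C)C)C(C)C)CC/C=C/B(C1CCCCC1)C1CCCCC1
F5 | step 9 | ethyl[(1E,5R,6R)-6-methyl-7-methylidene-10-oxo-5-[(triisopropylsilyl)oxy]dec-1-en-1-yl]zinc | O=CCCC(=C)[C@@H](C)[C@H](O[Si](C(C)C)(C(C)C)C(C)C)CC/C=C/[Zn]CC
F6 | step 11 | (1R,2E,6R,7R)-7-methyl-8-methylidene-6-[(triisopropylsilyl)oxy]cyclodec-2-en-1-yl 4-nitrobenzoate | C1CC(=C)[C@@H](C)[C@H](O[Si](C(C)C)(C(C)C)C(C)C)CC/C=C/[C@@H]1OC(=O)c2ccc(cc2)[N+](=O)[O-]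
F7 | step 15 | dibutylstannylene acetal of 22: 8α,9α-(dibutylstannanediyldioxy)-3α-(triisopropylsilyloxy)-11,12,13-trinoreremophilane | C1C[C@]2(C)[C@@H](C)[C@H](O[Si](C(C)C)(C(C)C)C(C)C)CC[C@H]2[C@H](O[Sn](CCCC)(CCCC)O3)[C@@H]13
F8 | step 15 | (3R,4R,5R,9S,10R)-9α-hydroxy-3α-(triisopropylsilyloxy)-11,12,13-trinoreremophilan-8-one | C1C[C@]2(C)[C@@H](C)[C@H](O[Si](C(C)C)(C(C)C)C(C)C)CC[C@H]2[C@H](O)C1=O
A1 | alternative 1 | 3-methylcyclohex-2-en-1-one | CC1=CC(=O)CCC1
A2 | alternative 1 | (2R,3R)-2-allyl-3-methyl-3-vinylcyclohexan-1-one | O=C1CCC[C@](C)(C=C)[C@H]1CC=C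
A3 | alternative 2 | ring A seco-aldehyde: C8 aldehyde with C9 senecioate, C5 prenyl, C3 tiglate, configured as in the target | CC(C)=CC[C@]1(C)[C@@H](C)[C@H](OC(=O)/C(C)=C/C)CC[C@H]1[C@H](OC(=O)C=C(C)C)C=O
A4 | alternative 2 | 8β-alcohol of the target (8-dihydro target) | C=C(C)[C@@H]1C[C@]2(C)[C@@H](C)[C@H](OC(=O)/C(C)=C/C)CC[C@H]2[C@H](OC(=O)C=C(C)C)[C@H]1O
A5 | alternative 3 | acyclic trienal: (E)-β-methyl enal joined through C1-C4 to a 2-(tert-butyldimethylsilyloxy) diene, C3 triisopropylsilyl ether | O=C/C=C(\C)[C@@H](C)[C@H](O[Si](C(C)C)(C(C)C)C(C)C)CC/C=C/C(=C)O[Si](C)(C)C(C)(C)C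
A6 | alternative 3 | 6β-formyl-3α-(triisopropylsilyloxy)-8-(tert-butyldimethylsilyloxy)-11,12,13-trinoreremophil-8-ene | C1[C@@H](C=O)[C@]2(C)[C@@H](C)[C@H](O[Si](C(C)C)(C(C)C)C(C)C)CC[C@H]2C=C1O[Si](C)(C)C(C)(C)C
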